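A flat product reading tempts you to call the reaction finished, yet Friday's run went flat with 46.7% of its substrate still there. So follow what is left. Friday's final product equals 93.3% of the partner charge; this is the partner yield, the fraction of partner's charge that has become product once a flask stands flat, and I take partner as the limiting reagent there.

| flask | substrate | partner | remark | time |
|---|---|---|---|---|
| Thursday's | 0.033 M | 0.179 M | run made earlier |  |
| Friday's | 0.31 M | 0.179 M | run made earlier |  |
| spring | 0.060 M | 0.179 M |  | 8.0 min |
| noon | 0.15 M | 0.179 M |  | 8.0 min |
| midnight | 0.50 M | 0.179 M |  | 8.0 min |

| run | time / min | product / % | substrate / % |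
|---|---|---|---|
| Thursday's | 0.667 | 0 | 99.5 |
| Thursday's | 1.33 | 0 | 99.7 |
| Thursday's | 2.50 | 0 | 100.0 |
| Thursday's | 4.00 | 0.6 | 99.2 |
| Thursday's | 8.00 | 2.1 | 99.2 |
| Friday's | 0.667 | 0 | 99.8 |
| Friday's | 1.33 | 1.0 | 98.6 |
| Friday's | 2.50 | 28.7 | 69.6 |
| Friday's | 4.00 | 52.3 | 48.3 |
| Friday's | 8.00 | 53.9 | 46.7 |

(each reading ± 0.5 percentage points)

- a reading or a percentage of product counts all its forms, free or not
- the concentration of product that is asked is that of its free form alone
- "hardly changes" means that all values lie within two and a half points (for a concentration: within two and a half percent of the largest)

- [product] (only what is free in solution) at the end for spring, noon, midnight, in this order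
- the course of these numbers from the first flask to the last (falls, then rises / rises, then falls / rises all the way / falls all the way / hardly changes)

Now set out a ladder of times, as read from the runs. On the fastest rung stands Friday's burst: from 1.33 min to 4.00 min its substrate fraction has a half-life near 2.59 min, shorter than the new flasks' 8.0 min, and Friday's run stands flat inside that time. On the slowest rung stands Thursday's creep, with a half-life near 261 min, and its product is 2.1% at its last reading.

My own reckoning puts midnight, which is charged with more substrate than Friday's, on the fast rung. It should stand flat before its end with a fraction 66.6% of substrate left, which is one minus the partner yield times the partner-to-substrate charge ratio. I expect spring and noon still running at the end, and for those two flasks I name no order of finishing. The readings count every form of product, so I give no number for the free level.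

The forecast gives 0.001 M, 0.001 M and 0.001 M, a course that hardly changes, holding that “free product stays near 0.001 M in all three flasks”.

The flasks give 0.00253 M, 0.00284 M and 0.00240 M, a course that rises, then falls.

    crystals ⇌ product, rate k1*(cs1 - [product]) while solid is left; crystals form when [product] > cs1 (solubility = 2.40 mM, k = 0.320 s⁻¹)
    partner → decomposed reagent (k = 4.90 × 10⁻⁴ s⁻¹)
    substrate + partner + by-product → product + 2 by-product (k = 1.20 M⁻² s⁻¹)
    substrate + partner → product + by-product (k = 2.60 × 10⁻⁵ M⁻¹ s⁻¹)

In spring at 8.00 min, partner has a half-life of 24 min by the loss to decomposed reagent, shorter than the 37 min by the making of product. Midnight at 8.00 min has 66% of its substrate left against my 66.6%, with partner at 0%, while noon at 80.0 min has partner at 0.0186% and substrate at 3.03%, a partner yield of 81.3%.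

The data stem from a simulated flask for an exercise; the scatter is artificial.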